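**Retrosynthetic overview**
1. Irigenin 16 ⇐ tri-O-benzyl ether 15 by hydrogenolysis. Rings A and B are bought, and the 4-pyranone ring C is the only ring built, after the full carbon skeleton is in place.
2. 15 ⇐ β-keto acetal 13. Only the MOM-masked phenol is released, so O1–C2 closure gives the 6-OMe isomer and cannot give the 8-OMe isomer.
3. 13 ⇐ chalcone 12 by an oxidative 1,2-aryl shift that moves ring B onto the future C3.
4. 12 ⇐ acetophenone 10 + aldehyde 4 by Claisen–Schmidt aldol condensation, the key C–C bond that joins the two halves.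
5. 10 ⇐ phloroacetophenone 5 (dibenzylation, para-hydroxylation, O-methylation, MOM). 4 ⇐ 5-bromovanillin 1.

Assumption: irigenin has no stereocentre or stereoaxis, so it is achiral and the "single enantiomer" is the compound itself. The racemic centres in 11, 13 and 14 are erased later in the route.

**Step 1**
Reactants: 1 5-bromovanillin (3-bromo-4-hydroxy-5-methoxybenzaldehyde)
Product: 2 5-hydroxyvanillin (3,4-dihydroxy-5-methoxybenzaldehyde)
Conditions: NaOH (7 equiv), Cu powder (5 mol %), H2O, reflux, N2, 24 h; then HCl to pH 2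
Reagents that add atoms: sodium hydroxide [Na+].[OH-]
Why: This is a copper-catalysed Ullmann-type hydroxylation of the aryl bromide, and the para-phenoxide deactivates the aldehyde so no Cannizzaro reaction occurs.

**Step 2**
Reactants: 2 5-hydroxyvanillin
Product: 3 3-hydroxy-4,5-dimethoxybenzaldehyde
Conditions: Me2SO4 (1.05 equiv), Na2CO3 (1.1 equiv), acetone, reflux, 5 h
Reagents that add atoms: dimethyl sulfate COS(=O)(=O)OC
Why: In this Williamson methylation the weak base ionises only the much more acidic 4-OH (para to CHO), so only that oxygen is alkylated, and traces of the trimethyl ether are removed by base extraction.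

**Step 3**
Reactants: 3 3-hydroxy-4,5-dimethoxybenzaldehyde
Product: 4 3-(benzyloxy)-4,5-dimethoxybenzaldehyde
Conditions: BnBr (1.2 equiv), K2CO3 (1.5 equiv), DMF, 60 °C, 4 h
Reagents that add atoms: benzyl bromide BrCc1ccccc1
Why: This is a Williamson benzylation of the only free phenol, and the benzyl ether survives every later basic, oxidative and mildly acidic step.

**Step 4**
Reactants: 5 2,4,6-trihydroxyacetophenone (phloroacetophenone)
Product: 6 1-[2,4-bis(benzyloxy)-6-hydroxyphenyl]ethan-1-one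
Conditions: BnBr (2.05 equiv), K2CO3 (2.2 equiv), DMF, rt to 50 °C, 12 h
Reagents that add atoms: benzyl bromide BrCc1ccccc1
Why: This Williamson benzylation stops at the diether because the remaining ortho-OH is hydrogen-bonded to the acetyl carbonyl and is the least nucleophilic.

**Step 5**
Reactants: 6 1-[2,4-bis(benzyloxy)-6-hydroxyphenyl]ethan-1-one
Product: 8 1-[2,4-bis(benzyloxy)-3,6-dihydroxyphenyl]ethan-1-one, via aryl sulfate potassium salt 7 (not isolated)
Conditions: K2S2O8 (1.1 equiv), aq KOH, pyridine, 0 °C to rt, 24 h; acidify to pH 4–5 and extract unreacted 6 for recycling; aqueous phase made 2 M in HCl, 80 °C, 30 min, N2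
Reagents that add atoms: potassium peroxodisulfate [K+].[K+].[O-]S(=O)(=O)OOS(=O)(=O)[O-]
Why: In the Elbs persulfate oxidation the phenolate attacks the peroxide oxygen through its para carbon (between the two OBn groups), and mild acid hydrolysis of sulfate ester 7 then frees the hydroquinone.

**Step 6**
Reactants: 8 1-[2,4-bis(benzyloxy)-3,6-dihydroxyphenyl]ethan-1-one
Product: 9 1-[2,4-bis(benzyloxy)-6-hydroxy-3-methoxyphenyl]ethan-1-one
Conditions: Me2SO4 (1.05 equiv), K2CO3 (1.2 equiv), acetone, reflux, N2, 6 h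
Reagents that add atoms: dimethyl sulfate COS(=O)(=O)OC
Why: This is a partial Williamson methylation in which one equivalent of reagent alkylates the non-chelated 3-OH and leaves the carbonyl-chelated 6-OH untouched.

**Step 7**
Reactants: 9 1-[2,4-bis(benzyloxy)-6-hydroxy-3-methoxyphenyl]ethan-1-one
Product: 10 1-[2,4-bis(benzyloxy)-3-methoxy-6-(methoxymethoxy)phenyl]ethan-1-one
Conditions: NaH (1.2 equiv), DMF, 0 °C; MOMCl (1.3 equiv), 0 °C to rt, 2 h
Reagents that add atoms: chloromethyl methyl ether COCCl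
Why: MOM ether formation on the phenoxide masks the p-methoxyphenol unit against the later oxidant and labels the future ring oxygen with a group orthogonal to benzyl.

**Step 8**
Reactants: 10 1-[2,4-bis(benzyloxy)-3-methoxy-6-(methoxymethoxy)phenyl]ethan-1-one; 4 3-(benzyloxy)-4,5-dimethoxybenzaldehyde
Product: 12 (E)-1-[2,4-bis(benzyloxy)-3-methoxy-6-(methoxymethoxy)phenyl]-3-[3-(benzyloxy)-4,5-dimethoxyphenyl]prop-2-en-1-one, via racemic aldol adduct 11 (not isolated)
Conditions: 50% aq KOH (10 equiv), EtOH–THF 3:1, rt, 36–48 h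
Reagents that add atoms: none
Why: In this Claisen–Schmidt crossed aldol condensation only 10 can enolise and only 4 is an aldehyde, the carbinol centre of 11 is lost by E1cB dehydration, and the conjugated E-enone is the thermodynamic product.

**Step 9**
Reactants: 12 (E)-chalcone
Product: 13 (±)-1-[2,4-bis(benzyloxy)-3-methoxy-6-(methoxymethoxy)phenyl]-2-[3-(benzyloxy)-4,5-dimethoxyphenyl]-3,3-dimethoxypropan-1-one
Conditions: Tl(NO3)3·3H2O (1.1 equiv), MeOH–CH2Cl2 4:1, rt, 2–4 h; filter off TlNO3, wash with aq NaHCO3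
Reagents that add atoms: methanol CO
Why: In this thallium(III) nitrate oxidative rearrangement, methoxythallation of the enone is followed by a 1,2-shift of the electron-rich p-alkoxyaryl ring as Tl(III) leaves as Tl(I), and the new C2 centre is racemic and is removed in step 10.

**Step 10**
Reactants: 13 (±)-β-keto dimethyl acetal
Product: 15 5,7-bis(benzyloxy)-3-[3-(benzyloxy)-4,5-dimethoxyphenyl]-6-methoxy-4H-chromen-4-one, via free phenol acetal 14 (not isolated)
Conditions: conc. HCl (10% v/v), MeOH–THF 2:1, 60 °C, 2 h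
Reagents that add atoms: none
Why: Acid removes only the MOM group, and the single liberated ortho-phenol closes onto the masked aldehyde and loses methanol to give the aromatic pyranone, so the methoxy group ends up at C6.

**Step 11**
Reactants: 15 tri-O-benzylirigenin
Product: 16 irigenin (5,7-dihydroxy-3-(3-hydroxy-4,5-dimethoxyphenyl)-6-methoxy-4H-chromen-4-one)
Conditions: H2 (1 atm), 10% Pd/C, THF–MeOH 1:1, rt, stopped at full debenzylation (TLC, about 3 h)
Reagents that add atoms: none
Why: Catalytic hydrogenolysis cleaves the three benzyl aryl ethers under neutral conditions that leave the methyl ethers untouched and, with monitoring, spare the conjugated C2=C3 bond.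

**Compound list**
1 | 5-bromovanillin (3-bromo-4-hydroxy-5-methoxybenzaldehyde) | COc1cc(C=O)cc(Br)c1O | starting material
2 | 3,4-dihydroxy-5-methoxybenzaldehyde | COc1cc(C=O)cc(O)c1O | intermediate
3 | 3-hydroxy-4,5-dimethoxybenzaldehyde | COc1cc(C=O)cc(O)c1OC | intermediate
4 | 3-(benzyloxy)-4,5-dimethoxybenzaldehyde | COc1cc(C=O)cc(OCc2ccccc2)c1OC | intermediate
5 | 2,4,6-trihydroxyacetophenone | CC(=O)c1c(O)cc(O)cc1O | starting material
6 | 1-[2,4-bis(benzyloxy)-6-hydroxyphenyl]ethan-1-one | CC(=O)c1c(O)cc(OCc2ccccc2)cc1OCc1ccccc1 | intermediate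
7 | potassium 3-acetyl-2,6-bis(benzyloxy)-4-hydroxyphenyl sulfate | [K+].CC(=O)c1c(O)cc(OCc2ccccc2)c(OS(=O)(=O)[O-])c1OCc1ccccc1 | intermediate
8 | 1-[2,4-bis(benzyloxy)-3,6-dihydroxyphenyl]ethan-1-one | CC(=O)c1c(O)cc(OCc2ccccc2)c(O)c1OCc1ccccc1 | intermediate
9 | 1-[2,4-bis(benzyloxy)-6-hydroxy-3-methoxyphenyl]ethan-1-one | CC(=O)c1c(O)cc(OCc2ccccc2)c(OC)c1OCc1ccccc1 | intermediate
10 | 1-[2,4-bis(benzyloxy)-3-methoxy-6-(methoxymethoxy)phenyl]ethan-1-one | CC(=O)c1c(OCOC)cc(OCc2ccccc2)c(OC)c1OCc1ccccc1 | intermediate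
11 | (±)-1-[2,4-bis(benzyloxy)-3-methoxy-6-(methoxymethoxy)phenyl]-3-[3-(benzyloxy)-4,5-dimethoxyphenyl]-3-hydroxypropan-1-one | COCOc1cc(OCc2ccccc2)c(OC)c(OCc2ccccc2)c1C(=O)CC(O)c1cc(OC)c(OC)c(OCc2ccccc2)c1 | intermediate
12 | (E)-1-[2,4-bis(benzyloxy)-3-methoxy-6-(methoxymethoxy)phenyl]-3-[3-(benzyloxy)-4,5-dimethoxyphenyl]prop-2-en-1-one | COCOc1cc(OCc2ccccc2)c(OC)c(OCc2ccccc2)c1C(=O)/C=C/c1cc(OC)c(OC)c(OCc2ccccc2)c1 | intermediate
13 | (±)-1-[2,4-bis(benzyloxy)-3-methoxy-6-(methoxymethoxy)phenyl]-2-[3-(benzyloxy)-4,5-dimethoxyphenyl]-3,3-dimethoxypropan-1-one | COCOc1cc(OCc2ccccc2)c(OC)c(OCc2ccccc2)c1C(=O)C(C(OC)OC)c1cc(OC)c(OC)c(OCc2ccccc2)c1 | intermediate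
14 | (±)-1-[2,4-bis(benzyloxy)-6-hydroxy-3-methoxyphenyl]-2-[3-(benzyloxy)-4,5-dimethoxyphenyl]-3,3-dimethoxypropan-1-one | COC(OC)C(C(=O)c1c(O)cc(OCc2ccccc2)c(OC)c1OCc1ccccc1)c1cc(OC)c(OC)c(OCc2ccccc2)c1 | intermediate
15 | 5,7-bis(benzyloxy)-3-[3-(benzyloxy)-4,5-dimethoxyphenyl]-6-methoxy-4H-chromen-4-one | COc1cc(-c2coc3cc(OCc4ccccc4)c(OC)c(OCc4ccccc4)c3c2=O)cc(OCc2ccccc2)c1OC | intermediate
16 | irigenin | COc1cc(-c2coc3cc(O)c(OC)c(O)c3c2=O)cc(O)c1OC | target

**Step count**
There are 11 steps in total. The longest linear sequence is 8 steps (5 → 6 → 8 → 9 → 10 → 12 → 13 → 15 → 16, steps 4–11). The aldehyde branch (steps 1–3) joins at step 8.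

**Three steps most likely to fail**

Step 5 (Elbs oxidation). Conversion is typically modest, 6 dissolves poorly in aqueous alkali, and the hydroquinone is air-sensitive. The fallback sets out from 6. It replaces persulfate attack with a Teuber oxidation, using Fremy's salt (2.5 equiv) in KH2PO4 buffer and acetone–water at rt. This oxidises the free para position to give 2-acetyl-3,5-bis(benzyloxy)-1,4-benzoquinone F1. That quinone is reduced at once with aqueous Na2S2O4 in EtOAc, and the route is rejoined at 8.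

Step 9 (thallium-mediated aryl shift). The flanked 4-methoxy group lowers the migratory aptitude of ring B. The nitric acid released can also begin to strip the MOM group while oxidant is still present. The fallback sets out from 12 and moves the aroyl group instead of the aryl group. Weitz–Scheffer epoxidation (30% H2O2, aq NaOH, MeOH–THF, rt) gives the racemic trans-chalcone epoxide F2. BF3·OEt2 (CH2Cl2, 0 °C, minutes) opens it at the benzylic carbon and triggers a 1,2-aroyl shift to give the α-formyl deoxybenzoin F3. HCl in MeOH–THF at 60 °C then removes the MOM group and cyclodehydrates, and the route is rejoined at 15.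

Step 2 (mono-methylation of the catechol). Over-methylation or some 3-O-methylation would contaminate ring B with isomers that are hard to separate. The fallback sets out from 1 and fixes both methyl ethers before the third oxygen is introduced. MeI and K2CO3 in DMF give 3-bromo-4,5-dimethoxybenzaldehyde F4. Miyaura borylation (B2pin2, Pd(dppf)Cl2, KOAc, dioxane, 90 °C) gives 3,4-dimethoxy-5-(4,4,5,5-tetramethyl-1,3,2-dioxaborolan-2-yl)benzaldehyde F5. Oxidation with NaBO3·4H2O in THF–water at rt converts the C–B bond to C–OH without touching the aldehyde, and the route is rejoined at 3.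

**Further compounds**
F1 | step 5 | 2-acetyl-3,5-bis(benzyloxy)cyclohexa-2,5-diene-1,4-dione | CC(=O)C1=C(OCc2ccccc2)C(=O)C(OCc2ccccc2)=CC1=O
F2 | step 9 | rac-trans-[2,4-bis(benzyloxy)-3-methoxy-6-(methoxymethoxy)phenyl]{3-[3-(benzyloxy)-4,5-dimethoxyphenyl]oxiran-2-yl}methanone (one enantiomer drawn) | COCOc1cc(OCc2ccccc2)c(OC)c(OCc2ccccc2)c1C(=O)[C@@H]3O[C@H]3c4cc(OC)c(OC)c(OCc5ccccc5)c4
F3 | step 9 | (±)-3-[2,4-bis(benzyloxy)-3-methoxy-6-(methoxymethoxy)phenyl]-2-[3-(benzyloxy)-4,5-dimethoxyphenyl]-3-oxopropanal | COCOc1cc(OCc2ccccc2)c(OC)c(OCc2ccccc2)c1C(=O)C(C=O)c1cc(OC)c(OC)c(OCc2ccccc2)c1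
F4 | step 2 | 3-bromo-4,5-dimethoxybenzaldehyde | COc1cc(C=O)cc(Br)c1OC
F5 | step 2 | 3,4-dimethoxy-5-(4,4,5,5-tetramethyl-1,3,2-dioxaborolan-2-yl)benzaldehyde | COc1cc(C=O)cc(B2OC(C)(C)C(C)(C)O2)c1OC
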